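The aryl C1–OH oxygen and the neighbouring C6 chain CH(CH3)–CH2–CH2–CH= of the target are treated as the opened form of a seven-membered aryl lactone, which is disconnected at the aryl C–O bond to a tetralone. A Baeyer–Villiger oxidation converts the six-membered carbocycle of (R)-6-methoxy-4-methyl-1-tetralone into the benzoxepinone in one operation. It places oxygen para to OMe and turns C1–C4 of the saturated ring into the future side chain, with the benzylic methyl stereocentre intact. The precursor is a benzo-fused cyclohexanone whose carbonyl-bearing aryl carbon is para to OMe and whose C4 carries the R-configured methyl group, set by iridium-catalysed asymmetric hydrogenation.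

Key step: step 4

Remark on numbering: in the target arene, C1 bears OH, C2 the trienoyl group, C4 OMe and C6 the alkyl chain.
Assumption: the antipode of the phosphinooxazoline ligand that delivers the R tetralin is fixed by a pilot hydrogenation. The descriptor then stays R in every later compound, because the priority order aryl > CH2 > CH3 > H never changes.

Step 1
Reactants: 1 7-methoxy-1-tetralone; 2 methylmagnesium bromide
Product: 4 7-methoxy-1-methyl-3,4-dihydronaphthalene, via tertiary alcohol 3 (not isolated)
Conditions: MeMgBr (1.5 equiv), THF, 0 °C → rt; then 6 M HCl, rt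
Reagents that add atoms: none
Why: Grignard 1,2-addition to the aryl ketone gives the tertiary benzylic alcohol, which on acid quench should undergo E1 dehydration to the conjugated, endocyclic trisubstituted alkene (the thermodynamic Zaitsev product).

Step 2
Reactants: 4 7-methoxy-1-methyl-3,4-dihydronaphthalene
Product: 5 (R)-7-methoxy-1-methyl-1,2,3,4-tetrahydronaphthalene
Conditions: H2 (50 bar), [Ir(cod)(L*)][B(3,5-(CF3)2C6H3)4] (1 mol %, L* = tBu-PHOX-type phosphinooxazoline), CH2Cl2, rt
Reagents that add atoms: none
Why: Iridium-catalysed asymmetric hydrogenation of an unfunctionalised trisubstituted aryl alkene, for which 1-methyl-3,4-dihydronaphthalenes are standard substrates; the chiral P,N ligand shields one enantioface so that both hydrogens should be delivered to the other, setting C1 as R.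

Step 3
Reactants: 5 (R)-7-methoxy-1-methyl-1,2,3,4-tetrahydronaphthalene
Product: 7 (R)-6-methoxy-4-methyl-3,4-dihydronaphthalen-1(2H)-one, via tetralol 6 (not isolated)
Conditions: DDQ (2.5 equiv), 1,4-dioxane/H2O (9:1), rt
Reagents that add atoms: water, O
Why: DDQ benzylic oxidation by hydride abstraction; only the C4 methylene is conjugated with the para OMe group, so its cation should be captured by water and the resulting carbinol oxidised on to the ketone, while the tertiary C1–H, meta to OMe, and with it the stereocentre stay untouched.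

Step 4
Reactants: 7 (R)-6-methoxy-4-methyl-3,4-dihydronaphthalen-1(2H)-one
Product: 8 (R)-7-methoxy-5-methyl-4,5-dihydro-1-benzoxepin-2(3H)-one
Conditions: mCPBA (2 equiv), CF3CO2H (1 equiv), CH2Cl2, 0 °C → rt, dark; aq. Na2S2O3/NaHCO3
Reagents that add atoms: mCPBA (3-chloroperoxybenzoic acid), OOC(=O)c1cccc(Cl)c1
Why: The peracid adds to the protonated C1 carbonyl to give the Criegee tetrahedral adduct, and aryl carbon C8a then shifts from C1 to the proximal peroxide oxygen with loss of 3-chlorobenzoate; this is the Baeyer–Villiger oxidation of an aryl alkyl ketone, established for 1-tetralones giving 4,5-dihydro-1-benzoxepin-2(3H)-ones. The seven-membered ring is not closed end to end but arises by ring expansion, the oxygen being inserted into the C1–C8a bond of the six-membered carbocycle. No stereocentre is created; C4 is three bonds from the carbonyl, is not enolisable and takes no part in the shift, so its R configuration should be retained. The selectivity required is migration of aryl rather than the C2 methylene, and it is secured by the OMe group para to C8a, which stabilises the electron-deficient migrating carbon, whereas a primary alkyl group is a poor migrator. The acid co-catalyst speeds adduct formation on this conjugated, donor-substituted ketone, and cold, dilute conditions are chosen to spare the anisole ring from electrophilic hydroxylation.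

Step 5
Reactants: 8 (R)-7-methoxy-5-methyl-4,5-dihydro-1-benzoxepin-2(3H)-one
Product: 9 (5R)-7-methoxy-5-methyl-2,3,4,5-tetrahydro-1-benzoxepin-2-ol (anomeric mixture, in equilibrium with its open hydroxy aldehyde form)
Conditions: i-Bu2AlH (1.05 equiv), CH2Cl2, −78 °C; MeOH, then aq. potassium sodium tartrate
Reagents that add atoms: none
Why: Partial reduction of a lactone with i-Bu2AlH; the aluminium-bound tetrahedral hemiacetal should persist at −78 °C and release the lactol only on work-up, as is routine for dihydrocoumarin-type aryl lactones.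

Step 6
Reactants: 9 (5R)-7-methoxy-5-methyl-2,3,4,5-tetrahydro-1-benzoxepin-2-ol; 10 tert-butyl (triphenylphosphoranylidene)acetate
Product: 12 tert-butyl (2E,6R)-6-(2-hydroxy-5-methoxyphenyl)hept-2-enoate, via hydroxy aldehyde 11 (not isolated)
Conditions: 10 (1.5 equiv), toluene, 80 °C
Reagents that add atoms: none
Why: Wittig olefination of the lactol through its open aldehyde tautomer with a stabilised ylide, which should give the E enoate under thermodynamic control; the phenol is not acidic enough to quench the ylide, and oxa-Michael closure would need an unfavourable seven-membered ring.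

Step 7
Reactants: 12 tert-butyl (2E,6R)-6-(2-hydroxy-5-methoxyphenyl)hept-2-enoate
Product: 14 tert-butyl (2E,6R)-6-(3-formyl-2-hydroxy-5-methoxyphenyl)hept-2-enoate, via hydroxymethyl phenol 13 (not isolated)
Conditions: MgCl2 (2 equiv), Et3N (4 equiv), (CH2O)n (6 equiv), MeCN, reflux; 1 M HCl
Reagents that add atoms: formaldehyde (from paraformaldehyde), C=O
Why: Casnati–Skattebøl magnesium-mediated ortho-formylation; the magnesium phenoxide delivers formaldehyde to the only free ortho carbon, and a second formaldehyde oxidises the hydroxymethyl phenoxide by Oppenauer-type hydride transfer, while the hindered enoate should be inert.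

Step 8
Reactants: 14 tert-butyl (2E,6R)-6-(3-formyl-2-hydroxy-5-methoxyphenyl)hept-2-enoate; 2 methylmagnesium bromide
Product: 15 tert-butyl (2E,6R)-6-[2-hydroxy-3-(1-hydroxyethyl)-5-methoxyphenyl]hept-2-enoate (both carbinol epimers)
Conditions: MeMgBr (2.3 equiv), THF, −78 °C; aq. NH4Cl
Reagents that add atoms: none
Why: Grignard addition; the first equivalent forms the magnesium phenoxide and the second should add to the chelated aldehyde far faster than to the tert-butyl enoate at −78 °C, the new carbinol centre being uncontrolled and removed in step 9.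

Step 9
Reactants: 15 tert-butyl (2E,6R)-6-[2-hydroxy-3-(1-hydroxyethyl)-5-methoxyphenyl]hept-2-enoate
Product: 16 tert-butyl (2E,6R)-6-(3-acetyl-2-hydroxy-5-methoxyphenyl)hept-2-enoate
Conditions: MnO2 (activated, 15 equiv), CH2Cl2, rt
Reagents that add atoms: none
Why: Manganese dioxide oxidation of a benzylic alcohol; this mild surface oxidant should leave the enoate alone and spare the phenol, whose ortho and para positions are all substituted.

Step 10
Reactants: 17 (E)-4,4-dimethoxybut-2-enal; 10 tert-butyl (triphenylphosphoranylidene)acetate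
Product: 18 tert-butyl (2E,4E)-6,6-dimethoxyhexa-2,4-dienoate
Conditions: 10 (1.1 equiv), CH2Cl2, rt
Reagents that add atoms: none
Why: Wittig olefination of an enal with a stabilised ylide, expected to be E-selective; the acetal and the existing E alkene are not affected.

Step 11
Reactants: 18 tert-butyl (2E,4E)-6,6-dimethoxyhexa-2,4-dienoate
Product: 19 tert-butyl (2E,4E)-6-oxohexa-2,4-dienoate
Conditions: p-TsOH·H2O (cat.), acetone/H2O, rt
Reagents that add atoms: water, O
Why: Acid-catalysed acetal hydrolysis under conditions too mild to cleave the tert-butyl ester; the E,E geometry is the thermodynamic one.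

Step 12
Reactants: 16 tert-butyl (2E,6R)-6-(3-acetyl-2-hydroxy-5-methoxyphenyl)hept-2-enoate; 19 tert-butyl (2E,4E)-6-oxohexa-2,4-dienoate
Product: 21 tert-butyl (2E,4E,6E)-8-{3-[(2R,5E)-7-tert-butoxy-7-oxohept-5-en-2-yl]-2-hydroxy-5-methoxyphenyl}-8-oxoocta-2,4,6-trienoate, via aldol adduct 20 (not isolated)
Conditions: Ba(OH)2·8H2O (2 equiv), MeOH/THF, 0 °C → rt, dark, slow addition of 19; cold aq. citric acid
Reagents that add atoms: none
Why: Claisen–Schmidt (crossed aldol) condensation of a 2'-hydroxyacetophenone with a non-enolisable unsaturated aldehyde, so only the methyl ketone can act as the nucleophile; E1cB loss of water from the aldol should give the fully conjugated E trienone, and tert-butyl esters resist methoxide and hydroxide at rt.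

Step 13
Reactants: 21 tert-butyl (2E,4E,6E)-8-{3-[(2R,5E)-7-tert-butoxy-7-oxohept-5-en-2-yl]-2-hydroxy-5-methoxyphenyl}-8-oxoocta-2,4,6-trienoate
Product: 22 (2E,4E,6E)-8-{3-[(2R,5E)-6-carboxyhex-5-en-2-yl]-2-hydroxy-5-methoxyphenyl}-8-oxoocta-2,4,6-trienoic acid (CNP0274934.1)
Conditions: CF3CO2H/CH2Cl2 (1:4), 0 °C → rt, dark; evaporation below rt
Reagents that add atoms: none
Why: Acidolysis of both tert-butyl esters by alkyl–oxygen cleavage with loss of isobutene; the aryl methyl ether, the hydrogen-bonded hydroxy ketone and the stereocentre should survive brief exposure to this non-nucleophilic acid.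

Compound list
1 | 7-methoxy-1-tetralone (7-methoxy-3,4-dihydronaphthalen-1(2H)-one) | COc1ccc2CCCC(=O)c2c1 | starting material
2 | methylmagnesium bromide | C[Mg]Br | starting material
3 | 7-methoxy-1-methyl-1,2,3,4-tetrahydronaphthalen-1-ol, racemic, formed in the flask | COc1ccc2CCCC(C)(O)c2c1 | intermediate
4 | 7-methoxy-1-methyl-3,4-dihydronaphthalene | COc1ccc2CCC=C(C)c2c1 | intermediate
5 | (R)-7-methoxy-1-methyl-1,2,3,4-tetrahydronaphthalene | COc1ccc2c(c1)[C@H](C)CCC2 | intermediate
6 | (4R)-6-methoxy-4-methyl-1,2,3,4-tetrahydronaphthalen-1-ol, both C1 epimers, formed in the flask | COc1ccc2c(c1)[C@H](C)CCC2O | intermediate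
7 | (R)-6-methoxy-4-methyl-3,4-dihydronaphthalen-1(2H)-one | COc1ccc2c(c1)[C@H](C)CCC2=O | intermediate
8 | (R)-7-methoxy-5-methyl-4,5-dihydro-1-benzoxepin-2(3H)-one | COc1ccc2c(c1)[C@H](C)CCC(=O)O2 | intermediate
9 | (5R)-7-methoxy-5-methyl-2,3,4,5-tetrahydro-1-benzoxepin-2-ol, anomeric mixture | COc1ccc2c(c1)[C@H](C)CCC(O)O2 | intermediate
10 | tert-butyl (triphenylphosphoranylidene)acetate | CC(C)(C)OC(=O)C=P(c1ccccc1)(c1ccccc1)c1ccccc1 | starting material
11 | (R)-4-(2-hydroxy-5-methoxyphenyl)pentanal, open form of 9, formed in the flask | COc1ccc(O)c(c1)[C@H](C)CCC=O | intermediate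
12 | tert-butyl (2E,6R)-6-(2-hydroxy-5-methoxyphenyl)hept-2-enoate | COc1ccc(O)c(c1)[C@H](C)CC/C=C/C(=O)OC(C)(C)C | intermediate
13 | tert-butyl (2E,6R)-6-[2-hydroxy-3-(hydroxymethyl)-5-methoxyphenyl]hept-2-enoate, formed in the flask | COc1cc(CO)c(O)c(c1)[C@H](C)CC/C=C/C(=O)OC(C)(C)C | intermediate
14 | tert-butyl (2E,6R)-6-(3-formyl-2-hydroxy-5-methoxyphenyl)hept-2-enoate | COc1cc(C=O)c(O)c(c1)[C@H](C)CC/C=C/C(=O)OC(C)(C)C | intermediate
15 | tert-butyl (2E,6R)-6-[2-hydroxy-3-(1-hydroxyethyl)-5-methoxyphenyl]hept-2-enoate, both carbinol epimers | COc1cc(C(C)O)c(O)c(c1)[C@H](C)CC/C=C/C(=O)OC(C)(C)C | intermediate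
16 | tert-butyl (2E,6R)-6-(3-acetyl-2-hydroxy-5-methoxyphenyl)hept-2-enoate | COc1cc(C(C)=O)c(O)c(c1)[C@H](C)CC/C=C/C(=O)OC(C)(C)C | intermediate
17 | (E)-4,4-dimethoxybut-2-enal (fumaraldehyde mono(dimethyl acetal)) | COC(OC)/C=C/C=O | starting material
18 | tert-butyl (2E,4E)-6,6-dimethoxyhexa-2,4-dienoate | COC(OC)/C=C/C=C/C(=O)OC(C)(C)C | intermediate
19 | tert-butyl (2E,4E)-6-oxohexa-2,4-dienoate | O=C/C=C/C=C/C(=O)OC(C)(C)C | intermediate
20 | tert-butyl (2E,4E)-8-{3-[(2R,5E)-7-tert-butoxy-7-oxohept-5-en-2-yl]-2-hydroxy-5-methoxyphenyl}-6-hydroxy-8-oxoocta-2,4-dienoate, both C6 epimers, formed in the flask | COc1cc(C(=O)CC(O)/C=C/C=C/C(=O)OC(C)(C)C)c(O)c(c1)[C@H](C)CC/C=C/C(=O)OC(C)(C)C | intermediate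
21 | tert-butyl (2E,4E,6E)-8-{3-[(2R,5E)-7-tert-butoxy-7-oxohept-5-en-2-yl]-2-hydroxy-5-methoxyphenyl}-8-oxoocta-2,4,6-trienoate | COc1cc(C(=O)/C=C/C=C/C=C/C(=O)OC(C)(C)C)c(O)c(c1)[C@H](C)CC/C=C/C(=O)OC(C)(C)C | intermediate
22 | (2E,4E,6E)-8-{3-[(2R,5E)-6-carboxyhex-5-en-2-yl]-2-hydroxy-5-methoxyphenyl}-8-oxoocta-2,4,6-trienoic acid | COc1cc(C(=O)/C=C/C=C/C=C/C(=O)O)c(O)c(c1)[C@H](C)CC/C=C/C(=O)O | target

Total step count: 13. Longest linear sequence: 11 (steps 1–9, 12 and 13); steps 10 and 11 make the side fragment 19.

Steps most likely to fail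

Step 12. The base may consume the doubly activated dienal 19 by conjugate addition of methoxide or enolate and by oligomerisation faster than aldol addition and dehydration occur. The phenoxide may also close onto the new enone by oxa-Michael addition. The fallback sets out from 16 and comes back at 21, building the chain in two stages. Claisen–Schmidt condensation of 16 with the base-stable acetal aldehyde 17 (Ba(OH)2·8H2O, MeOH) passes through the β-hydroxy ketone tert-butyl (2E,6R)-6-{3-[(4E)-3-hydroxy-6,6-dimethoxyhex-4-enoyl]-2-hydroxy-5-methoxyphenyl}hept-2-enoate F3. This dehydrates in the flask to the dienone acetal tert-butyl (2E,6R)-6-{3-[(2E,4E)-6,6-dimethoxyhexa-2,4-dienoyl]-2-hydroxy-5-methoxyphenyl}hept-2-enoate F4. Acetal hydrolysis (p-TsOH·H2O, wet acetone) gives the dienone aldehyde tert-butyl (2E,6R)-6-{3-[(2E,4E)-6-oxohexa-2,4-dienoyl]-2-hydroxy-5-methoxyphenyl}hept-2-enoate F5. Wittig olefination of its aldehyde, not its ketone, with ylide 10 then gives 21.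

Step 4. Peracid addition to the conjugated, donor-substituted ketone may be slow enough for electrophilic oxidation of the anisole ring, partial migration of the C2 methylene, or acid-promoted opening of the aryl lactone to compete. The fallback sets out from 7 and comes back at 9, forming the same aryl C–O bond by a Hock rearrangement. NaBH4 in MeOH reduces 7 to tetralol 6. Aqueous H2O2 with catalytic H2SO4 in Et2O at 0 °C exchanges the para-methoxy-activated benzylic hydroxyl for a hydroperoxide, giving (4R)-1-hydroperoxy-6-methoxy-4-methyl-1,2,3,4-tetrahydronaphthalene F1. BF3·OEt2 in CH2Cl2 at 0 °C then triggers aryl migration to oxygen with loss of water, and water capture of the cyclic oxocarbenium ion on quench gives lactol 9.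

Step 5. The aluminium hemiacetal may collapse with loss of the phenoxide before the quench, so that the liberated aldehyde is reduced further to the diol. The fallback sets out from 8 and comes back at 9. Aminolysis of 8 with MeNHOMe·HCl and i-PrMgCl in THF at −20 °C opens the lactone to the Weinreb amide (R)-4-(2-hydroxy-5-methoxyphenyl)-N-methoxy-N-methylpentanamide F2. Reduction with LiAlH4 or excess i-Bu2AlH at −78 °C forms a stable chelate that releases the aldehyde only on work-up, giving 9 in equilibrium with 11.

Further compounds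
F1 | step 4 | (4R)-1-hydroperoxy-6-methoxy-4-methyl-1,2,3,4-tetrahydronaphthalene, both C1 epimers | COc1ccc2c(c1)[C@H](C)CCC2OO
F2 | step 5 | (R)-4-(2-hydroxy-5-methoxyphenyl)-N-methoxy-N-methylpentanamide | COc1ccc(O)c(c1)[C@H](C)CCC(=O)N(C)OC
F3 | step 12 | tert-butyl (2E,6R)-6-{3-[(4E)-3-hydroxy-6,6-dimethoxyhex-4-enoyl]-2-hydroxy-5-methoxyphenyl}hept-2-enoate, both carbinol epimers | COc1cc(C(=O)CC(O)/C=C/C(OC)OC)c(O)c(c1)[C@H](C)CC/C=C/C(=O)OC(C)(C)C
F4 | step 12 | tert-butyl (2E,6R)-6-{3-[(2E,4E)-6,6-dimethoxyhexa-2,4-dienoyl]-2-hydroxy-5-methoxyphenyl}hept-2-enoate | COc1cc(C(=O)/C=C/C=C/C(OC)OC)c(O)c(c1)[C@H](C)CC/C=C/C(=O)OC(C)(C)C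
F5 | step 12 | tert-butyl (2E,6R)-6-{3-[(2E,4E)-6-oxohexa-2,4-dienoyl]-2-hydroxy-5-methoxyphenyl}hept-2-enoate | COc1cc(C(=O)/C=C/C=C/C=O)c(O)c(c1)[C@H](C)CC/C=C/C(=O)OC(C)(C)C
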